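(The numbers in the tables are calculated from invented constants; scatter was added.)

Target in the blue run grows by 20 percentage points from 5.00 min to 15.0 min, but by 5.1 points from 25.0 min to 40.0 min, with 39.1% of the electrophile still there.

| flask | electrophile | nucleophile | solid base | remark | time |
|---|---|---|---|---|---|
| teal | 0.40 M (fed, over 2.0 min) | 1.1 equiv | 1.4 equiv | run made earlier; the fed solution adds 0.25 times the starting volume |  |
| blue | 0.40 M (fed, over 2.0 min) | 1.1 equiv | 3.7 equiv | run made earlier; the fed solution adds 0.25 times the starting volume |  |
| amber | 0.40 M (fed, over 2.0 min) | 1.1 equiv | 6 equiv | run made earlier; the fed solution adds 0.25 times the starting volume |  |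
| Tuesday's | 0.20 M (fed, over 6.0 min) | 1.10 equiv | 2.00 equiv | the fed solution adds 0.25 times the starting volume | 40 min |
| Saturday's | 0.40 M (fed, over 2.0 min) | 1.10 equiv | 2.00 equiv | the fed solution adds 0.25 times the starting volume | 40 min |
| Monday's | 0.40 M (fed, over 2.0 min) | 0.740 equiv | 2.00 equiv | the fed solution adds 0.25 times the starting volume | 40 min |
| Thursday's | 0.12 M (fed, over 2.0 min) | 4.40 equiv | 6.00 equiv | the fed solution adds 0.25 times the starting volume | 40 min |
| Friday's | 0.40 M (fed, over 2.0 min) | 0.550 equiv | 2.00 equiv | the fed solution adds 0.25 times the starting volume | 40 min |
| Sunday's | 1.2 M (fed, over 2.0 min) | 0.740 equiv | 2.00 equiv | the fed solution adds 0.25 times the starting volume | 40 min |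

- teal (time / min: target / %, electrophile / %): 10.0: 41.4, 57.6; 20.0: 51.8, 47.2; 30.0: 56.1, 42.6; 40.0: 59.0, 39.4
- blue (time / min: target / %, electrophile / %): 5.00: 27.9, 72.1; 15.0: 48.1, 50.9; 25.0: 54.8, 43.7; 40.0: 59.9, 39.1
- amber (time / min: target / %, electrophile / %): 5.00: 27.8, 71.8; 15.0: 48.5, 51.3; 25.0: 55.0, 44.3; 40.0: 59.5, 39.4

(scatter of a reading: 0.3 percentage points)

- charges are per starting volume, the dose included; the dosed solution carries all of it
- given per volume of solution although it is solid: solid base
- the earlier runs were read with a standard deviation of 0.3 percentage points
- on the list of suspects stand: electrophile + nucleophile -> acid set free + target; nucleophile + acid set free <-> protonated nucleophile; acid set free + free base <-> salt of the base; electrophile -> decomposition product; solid base <-> free base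
- at the start none of the solid base is in solution

1. ranking by amount of target, in percent of the electrophile charged, from high to low, at 40 min (Tuesday's / Saturday's / Monday's / Thursday's / Friday's / Sunday's)
2. the same order at 2.0 min (Tuesday's / Saturday's / Monday's / Thursday's / Friday's / Sunday's)
3. the amount of target, in percent of the electrophile charged of the flask you put first, at 40 min
4. the amount of target, in percent of the electrophile charged of the flask you put last, at 40 min

If each target took one nucleophile, the blue run would still hold 50.1% of the charge as nucleophile, more than the electrophile left, and I see no reason for the stall in that. The suspects offer a second sink: the acid set free parks a second nucleophile as protonated nucleophile. So I carry the nucleophile cap, the fraction of the charge that becomes target if each target takes two nucleophile and no acid leaves them, which is the equivalents of nucleophile over two. For the blue run it is 55.0%, and the reading stands 4.9 points above it at 59.9%. With other charges of solid base the reading at that time is 59.0% with 1.4 equiv and 59.5% with 6 equiv.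

Monday's and Sunday's look nearly the same: both have 0.740 equiv of nucleophile, the limiting reagent, and 2.00 equiv of solid base. They differ in the electrophile charge, 0.40 M against 1.2 M. Both have a cap of 37.0%, so I expect both to end above it, as the blue run does. The cap gives no ranking between them, and teal, blue and amber stand at 0.40 M.

The forecast ranks Thursday's > Saturday's > Tuesday's > Monday's > Sunday's > Friday's at 40 min and Sunday's > Thursday's > Saturday's > Monday's > Friday's > Tuesday's at 2.0 min, with 96.5% first and 33% last. It gives Monday's about 42% and Sunday's about 39%, “because the creep is smaller per electrophile”.

The flask gives Thursday's > Saturday's > Tuesday's > Sunday's > Monday's > Friday's at 40 min and Sunday's > Thursday's > Saturday's > Monday's > Friday's > Tuesday's at 2.0 min, with 96.8% first and 33.6% last.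

    electrophile + nucleophile → acid set free + target (k = 0.00552 M⁻¹ s⁻¹)
    nucleophile + acid set free ⇌ protonated nucleophile, settled at all times (K = 3100 M⁻¹)
    acid set free + free base ⇌ salt of the base, settled at all times (K = 774 M⁻¹)
    electrophile → decomposition product (k = 8.33 × 10⁻⁶ s⁻¹)
    solid base ⇌ free base, rate k5*(cs5 - [free base]) while solid is left; crystals form when [free base] > cs5 (solubility = 23.0 mM, k = 0.0196 s⁻¹)

Monday's ends 6.1 points above its cap and Sunday's 8.7 points above the same cap, so the pair stands opposite to the forecast. As target formed in both flasks, unbound nucleophile fell: at 40.0 min Sunday's had 1.2% of its nucleophile unbound and Monday's 4.4%, with solid base still at 90.3% and 89.3% of charge. At that time the salt of the base stood 3.55 times as high in Sunday's as in Monday's, for 3.00 times the electrophile charge. Thursday's recipe with 1.10 equiv of nucleophile has a cap of 55.0%. That neighbour reaches 46.9% target at 40.0 min, below its cap, with 23.1% of its nucleophile unbound.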